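(The numbers in the tables were generated by integration for an exercise.)

Whatever the steps, a species whose amount has stopped changing is being made as fast as it is lost (the steady-state approximation). So I asked where target stops in this flask, and let the runs answer.

| setting | noon | spring | autumn | flask |
|---|---|---|---|---|
| substrate | 0.36 M | 0.36 M | 0.54 M | 0.36 M |
| reagent | 0.48 M | 1.1 M | 0.72 M | 0.720 M |
| remark | run made earlier | run made earlier | run made earlier |  |
| time |  |  |  | 40 min |

| run | time / min | target / % | isomer of the product / % |
|---|---|---|---|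
| noon | 1.33 | 1.5 | 0.9 |
| noon | 4.00 | 2.5 | 0.9 |
| noon | 6.00 | 3.9 | 1.5 |
| noon | 10.0 | 2.9 | 0 |
| noon | 15.0 | 5.1 | 2.0 |
| noon | 20.0 | 6.3 | 2.0 |
| noon | 25.0 | 7.5 | 2.2 |
| spring | 2.00 | 4.2 | 1.3 |
| spring | 3.00 | 5.0 | 0.9 |
| spring | 4.00 | 6.6 | 0 |
| spring | 6.00 | 5.7 | 2.8 |
| spring | 10.0 | 10.1 | 2.6 |
| spring | 15.0 | 10.2 | 1.3 |
| spring | 25.0 | 11.6 | 2.6 |
| autumn | 5.00 | 5.5 | 0.8 |
| autumn | 10.0 | 4.9 | 0.7 |
| autumn | 15.0 | 7.6 | 2.0 |
| autumn | 20.0 | 9.8 | 4.9 |
| autumn | 25.0 | 7.8 | 4.2 |

(each reading ± 1 percentage point)



* how much target the flask holds at 40 min, in percent of the substrate charged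
* how much isomer of the product the flask holds at 40 min, in percent of the substrate charged

At 4.00 min, spring held 2.64 times noon's target, on 2.29 times noon's reagent, so I took making as proportional to reagent. I assumed that the loss ignores reagent and that percentages ignore the substrate charge. The plateau percentage should then scale with reagent. Spring's readings from 10.0 min on average 10.6%; divided by spring's reagent that is 0.0967 M⁻¹, which puts the flask at 6.96%.

That transfer was the weak link: spring, with more reagent than the flask, should consume its substrate faster, which I expected to lower its plateau. Autumn has the flask's reagent, so I reforged the number from autumn's readings from 15.0 min on. This gave G, the plateau target per molar of reagent charged: 0.117 M⁻¹. The flask then comes to 8.40%. Late isomer over late target, pooled across the runs, reads 0.313, which gives 2.63% isomer.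

The forecast, reasoning that "The flask lies between noon and spring", stood at 11% target and 3.2% isomer, its target above mine.

The flask held 8.54% target and 3.03% isomer at 40 min.

    substrate + reagent ⇌ target (K = 0.340 M⁻¹, k = 3.40 × 10⁻⁴ M⁻¹ s⁻¹)
    target ⇌ isomer of the product (K = 0.350, k = 0.00130 s⁻¹)
    target → over-reaction product (k = 8.90 × 10⁻⁴ s⁻¹)

The flask's target had already stood at 8.53% at 20.0 min, and its final amount divided by the flask's reagent is 0.119 M⁻¹, beside G of 0.117 M⁻¹. Meanwhile over-reaction product reached 15.8%. A neighbouring flask, charged with 0.18 M of reagent, was reckoned the same way: G gives 2.11% target, and the isomer ratio gives 0.658% isomer. That neighbour held 2.54% target and 0.885% isomer at 40 min.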